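## Retrosynthetic overview

1. Target 18 ⇐ 2-isopropenyl diester 16 by oxidation of the C1' methyl group to the enal (SeO2, then Dess–Martin). 16 ⇐ silyl-protected methyl ketone 13 by methylenation of C1'=O, desilylation and acylation of C3–OH.
2. Strategic feature: in ring B (O1–C2–C3–C3a–C7a) the benzylic carbinol C3, the O1-bearing carbon C2 and the side-chain carbon C1' form a β-hydroxy-α-aryloxy ketone once C1' is a carbonyl carbon. This is an aldol retron with the 2,3-cis relation.
3. Key disconnection C2–C3: aldol 12 ⇐ 2-(2-oxopropoxy)benzaldehyde 10 by an L-proline 5-enolexo aldol that closes ring B and sets C2 and C3 together.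
4. 10 ⇐ double ozonolysis of 8 (styrene = masked formyl, methallyl ether = masked acetonyl). 8 ⇐ asymmetric transfer hydrogenation and isovalerylation of ketone 5. 5 ⇐ Suzuki vinylation and O-methallylation of bromophenol 1.
5. Ring order: ring A (benzene) comes with 1; ring B is the only ring formed, in step 6.

Key step: step 6

Assumption: 1, 2, 4 and 7 are taken as commercial, and L-proline is (S)-proline. The formyl group of the aldol precursor is carried as a vinyl group so that one ozonolysis unmasks both carbonyl groups under neutral conditions.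

## Route

Step 1
Reactants: 1 3'-bromo-4'-hydroxyacetophenone; 2 methallyl chloride
Product: 3 1-[3-bromo-4-(2-methylprop-2-en-1-yloxy)phenyl]ethan-1-one
Conditions: K2CO3, NaI (cat.), DMF, 60 °C
Reagents that add atoms: none
Why: Williamson ether synthesis on an acidic para-acyl phenol with an allylic chloride under iodide catalysis; the methallyl ether masks the later acetonyl ketone and is installed before any benzylic leaving group exists, so no quinone methide pathway is open.

Step 2
Reactants: 3 1-[3-bromo-4-(2-methylprop-2-en-1-yloxy)phenyl]ethan-1-one; 4 vinylboronic acid pinacol ester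
Product: 5 1-[3-ethenyl-4-(2-methylprop-2-en-1-yloxy)phenyl]ethan-1-one
Conditions: PdCl2(dppf) (cat.), K2CO3, 1,4-dioxane/H2O, 85 °C
Reagents that add atoms: none
Why: Suzuki–Miyaura vinylation of the aryl bromide; the vinyl group is a formyl equivalent that is inert to the coming ketone reduction, and the methallyl ether should survive because no soft nucleophile is present to intercept an allyl–palladium species.

Step 3
Reactants: 5 1-[3-ethenyl-4-(2-methylprop-2-en-1-yloxy)phenyl]ethan-1-one
Product: 6 (1R)-1-[3-ethenyl-4-(2-methylprop-2-en-1-yloxy)phenyl]ethan-1-ol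
Conditions: RuCl(p-cymene)[(R,R)-TsDPEN] (1 mol%), HCO2H/Et3N (5:2), CH2Cl2, rt
Reagents that add atoms: none
Why: Noyori asymmetric transfer hydrogenation of an aryl methyl ketone, in which the (R,R)-ligand is the one that delivers hydride to give (R)-1-arylethanols through the six-membered hydride/proton transfer organised by the arene–ligand contact; the reagent is selective for C=O, so both alkenes should be untouched.

Step 4
Reactants: 6 (1R)-1-[3-ethenyl-4-(2-methylprop-2-en-1-yloxy)phenyl]ethan-1-ol; 7 isovaleryl chloride
Product: 8 (1R)-1-[3-ethenyl-4-(2-methylprop-2-en-1-yloxy)phenyl]ethyl 3-methylbutanoate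
Conditions: Et3N, DMAP (cat.), CH2Cl2, 0 °C
Reagents that add atoms: none
Why: DMAP-catalysed O-acylation under basic conditions, which does not touch the C–O bond of the carbinol, so the (R) configuration is retained.

Step 5
Reactants: 8 (1R)-1-[3-ethenyl-4-(2-methylprop-2-en-1-yloxy)phenyl]ethyl 3-methylbutanoate
Product: 10 (1R)-1-[3-formyl-4-(2-oxopropoxy)phenyl]ethyl 3-methylbutanoate, via bis-ozonide 9 (not isolated)
Conditions: O3, CH2Cl2, −78 °C (Sudan red 7B end point); PPh3, −78 °C to rt
Reagents that add atoms: ozone O=[O+][O-]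
Why: Ozonolysis with reductive work-up cleaves both terminal alkenes, the styrene to the aryl aldehyde and the 1,1-disubstituted alkene to the methyl ketone; the work-up is neutral, so the keto aldehyde should not condense to 2-acetylbenzofuran, and the indicator limits ozone contact with the arene.

Step 6
Reactants: 10 (1R)-1-[3-formyl-4-(2-oxopropoxy)phenyl]ethyl 3-methylbutanoate
Product: 12 (1R)-1-[(2S,3R)-2-acetyl-3-hydroxy-2,3-dihydro-1-benzofuran-5-yl]ethyl 3-methylbutanoate, via L-proline (E)-enamine 11 (not isolated)
Conditions: L-proline (30 mol%), DMF, 0 °C to rt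
Reagents that add atoms: none
Why: L-Proline condenses with the aliphatic ketone of 10 to the (E)-enamine 11 on the O–CH2 side, whose oxygen-bearing carbon attacks the ortho formyl group while the carboxylic acid hydrogen-bonds the aldehyde oxygen, and hydrolysis of the resulting iminium ion releases 12 and the catalyst. The closest known reaction type is the amine-catalysed intramolecular enamine aldol (Hajos–Parrish-type aldolisation in its 5-enolexo form) of ortho-(2-oxoalkoxy)aryl carbonyl compounds to cis-2-acyl-2,3-dihydrobenzofuran-3-ols. Ring B (O1–C2–C3–C3a–C7a) closes by formation of C2–C3 in a 5-enolexo-trig aldol closure, the enamine double bond lying outside the new ring. C2 and C3 are created together: the proline stereocentre, through its carboxylic acid, fixes which face of the anti (E)-enamine is attacked (expected 2S), and the five-membered tether holds the aldehyde aryl group next to O1 so that the hydrogen-bonded oxygen ends up cis to the acetyl group (expected 3R). The step needs regioselectivity between the two possible enamines, which the substrate secures because the methyl-side enamine could only close a seven-membered ring and the aldehyde is non-enolisable; it also needs the aldol to stop before loss of water to 2-acetylbenzofuran, which the neutral medium, low temperature and prompt silylation in step 7 are meant to secure. The remote (R)-ester centre is a spectator and is not expected to influence the outcome.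

Step 7
Reactants: 12 (1R)-1-[(2S,3R)-2-acetyl-3-hydroxy-2,3-dihydro-1-benzofuran-5-yl]ethyl 3-methylbutanoate
Product: 13 (1R)-1-[(2S,3R)-2-acetyl-3-(triethylsilyloxy)-2,3-dihydro-1-benzofuran-5-yl]ethyl 3-methylbutanoate
Conditions: Et3SiCl, imidazole, DMF, 0 °C
Reagents that add atoms: chlorotriethylsilane CC[Si](Cl)(CC)CC
Why: Silylation of the secondary benzylic alcohol shuts off retro-aldol cleavage and removes the free hydroxyl before the titanium reagent is used; imidazole at 0 °C is too weak a base to enolise C2 or trigger β-elimination across C2–C3, so both new stereocentres should be kept.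

Step 8
Reactants: 13 (1R)-1-[(2S,3R)-2-acetyl-3-(triethylsilyloxy)-2,3-dihydro-1-benzofuran-5-yl]ethyl 3-methylbutanoate
Product: 14 (1R)-1-[(2R,3R)-2-(prop-1-en-2-yl)-3-(triethylsilyloxy)-2,3-dihydro-1-benzofuran-5-yl]ethyl 3-methylbutanoate
Conditions: Zn, CH2Br2, TiCl4 (reagent pre-formed and aged in THF, 0 °C); 13 in CH2Cl2, 0 °C to rt
Reagents that add atoms: dibromomethane BrCBr
Why: Takai–Lombardo methylenation, whose non-basic zinc–titanium methylene reagent converts enolisable ketones into 1,1-disubstituted alkenes without epimerising the α-centre C2 or eliminating the β-silyloxy group and leaves esters alone; the change of the C2 descriptor from S to R is only a change of CIP priorities.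

Step 9
Reactants: 14 (1R)-1-[(2R,3R)-2-(prop-1-en-2-yl)-3-(triethylsilyloxy)-2,3-dihydro-1-benzofuran-5-yl]ethyl 3-methylbutanoate
Product: 15 (1R)-1-[(2R,3R)-3-hydroxy-2-(prop-1-en-2-yl)-2,3-dihydro-1-benzofuran-5-yl]ethyl 3-methylbutanoate
Conditions: HF·pyridine, pyridine, THF, 0 °C
Reagents that add atoms: none
Why: Buffered fluoride cleavage of the Si–O bond; the pyridine buffer should keep the ortho-alkoxybenzylic C3–O bond from ionising, and the isovalerate ester is inert to these conditions.

Step 10
Reactants: 15 (1R)-1-[(2R,3R)-3-hydroxy-2-(prop-1-en-2-yl)-2,3-dihydro-1-benzofuran-5-yl]ethyl 3-methylbutanoate; 7 isovaleryl chloride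
Product: 16 (1R)-1-[(2R,3R)-3-(3-methylbutanoyloxy)-2-(prop-1-en-2-yl)-2,3-dihydro-1-benzofuran-5-yl]ethyl 3-methylbutanoate
Conditions: Et3N, DMAP (cat.), CH2Cl2, 0 °C to rt
Reagents that add atoms: none
Why: DMAP-catalysed acylation with retention at C3; the ester is put on only now, when C1' is an alkene carbon and C2–H is no longer acidic, so that base-induced elimination to the benzofuran is not expected.

Step 11
Reactants: 16 (1R)-1-[(2R,3R)-3-(3-methylbutanoyloxy)-2-(prop-1-en-2-yl)-2,3-dihydro-1-benzofuran-5-yl]ethyl 3-methylbutanoate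
Product: 17 (1R)-1-[(2R,3R)-2-(3-hydroxyprop-1-en-2-yl)-3-(3-methylbutanoyloxy)-2,3-dihydro-1-benzofuran-5-yl]ethyl 3-methylbutanoate
Conditions: SeO2 (0.5 equiv), t-BuOOH, CH2Cl2, rt
Reagents that add atoms: selenium dioxide O=[Se]=O (oxygen carrier); tert-butyl hydroperoxide CC(C)(C)OO (terminal oxidant)
Why: Riley allylic oxidation, an ene reaction of SeO2 at the terminal CH2 followed by a [2,3]-sigmatropic shift that returns the double bond and places oxygen on the methyl carbon; the methyl group is preferred over the hindered methine C2–H (order CH2 > CH3 > CH for 1,1-disubstituted alkenes), and any enal formed already at this stage is the target and passes through step 12 unchanged.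

Step 12
Reactants: 17 (1R)-1-[(2R,3R)-2-(3-hydroxyprop-1-en-2-yl)-3-(3-methylbutanoyloxy)-2,3-dihydro-1-benzofuran-5-yl]ethyl 3-methylbutanoate
Product: 18 (1R)-1-[(2R,3R)-3-(3-methylbutanoyloxy)-2-(3-oxoprop-1-en-2-yl)-2,3-dihydro-1-benzofuran-5-yl]ethyl 3-methylbutanoate
Conditions: Dess–Martin periodinane, NaHCO3, CH2Cl2, 0 °C to rt
Reagents that add atoms: none
Why: Dess–Martin oxidation of the primary allylic alcohol to the 2-substituted acrolein under buffered, non-basic conditions that should leave both esters and the three stereocentres untouched.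

## Compound list

1 | 3'-bromo-4'-hydroxyacetophenone | CC(=O)c1ccc(O)c(Br)c1 | starting material
2 | methallyl chloride (3-chloro-2-methylprop-1-ene) | CC(=C)CCl | starting material
3 | 1-[3-bromo-4-(2-methylprop-2-en-1-yloxy)phenyl]ethan-1-one | CC(=O)c1ccc(OCC(C)=C)c(Br)c1 | intermediate
4 | vinylboronic acid pinacol ester | C=CB1OC(C)(C)C(C)(C)O1 | starting material
5 | 1-[3-ethenyl-4-(2-methylprop-2-en-1-yloxy)phenyl]ethan-1-one | CC(=O)c1ccc(OCC(C)=C)c(C=C)c1 | intermediate
6 | (1R)-1-[3-ethenyl-4-(2-methylprop-2-en-1-yloxy)phenyl]ethan-1-ol | C=Cc1cc([C@@H](C)O)ccc1OCC(C)=C | intermediate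
7 | isovaleryl chloride | CC(C)CC(=O)Cl | starting material
8 | (1R)-1-[3-ethenyl-4-(2-methylprop-2-en-1-yloxy)phenyl]ethyl 3-methylbutanoate | C=Cc1cc([C@@H](C)OC(=O)CC(C)C)ccc1OCC(C)=C | intermediate
9 | bis-ozonide, (1R)-1-{4-[(3-methyl-1,2,4-trioxolan-3-yl)methoxy]-3-(1,2,4-trioxolan-3-yl)phenyl}ethyl 3-methylbutanoate (trioxolane carbons unassigned) | CC1(COc2ccc([C@@H](C)OC(=O)CC(C)C)cc2C2OOCO2)OOCO1 | intermediate (not isolated)
10 | (1R)-1-[3-formyl-4-(2-oxopropoxy)phenyl]ethyl 3-methylbutanoate | CC(=O)COc1ccc([C@@H](C)OC(=O)CC(C)C)cc1C=O | intermediate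
11 | L-proline (E)-enamine, (2S)-1-[(1E)-1-{2-formyl-4-[(1R)-1-(3-methylbutanoyloxy)ethyl]phenoxy}prop-1-en-2-yl]pyrrolidine-2-carboxylic acid | C/C(=C\Oc1ccc([C@@H](C)OC(=O)CC(C)C)cc1C=O)N1CCC[C@H]1C(=O)O | intermediate (not isolated)
12 | (1R)-1-[(2S,3R)-2-acetyl-3-hydroxy-2,3-dihydro-1-benzofuran-5-yl]ethyl 3-methylbutanoate (2,3-cis) | CC(=O)[C@H]1Oc2ccc([C@@H](C)OC(=O)CC(C)C)cc2[C@H]1O | intermediate
13 | (1R)-1-[(2S,3R)-2-acetyl-3-(triethylsilyloxy)-2,3-dihydro-1-benzofuran-5-yl]ethyl 3-methylbutanoate | CC(=O)[C@H]1Oc2ccc([C@@H](C)OC(=O)CC(C)C)cc2[C@H]1O[Si](CC)(CC)CC | intermediate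
14 | (1R)-1-[(2R,3R)-2-(prop-1-en-2-yl)-3-(triethylsilyloxy)-2,3-dihydro-1-benzofuran-5-yl]ethyl 3-methylbutanoate | C=C(C)[C@H]1Oc2ccc([C@@H](C)OC(=O)CC(C)C)cc2[C@H]1O[Si](CC)(CC)CC | intermediate
15 | (1R)-1-[(2R,3R)-3-hydroxy-2-(prop-1-en-2-yl)-2,3-dihydro-1-benzofuran-5-yl]ethyl 3-methylbutanoate | C=C(C)[C@H]1Oc2ccc([C@@H](C)OC(=O)CC(C)C)cc2[C@H]1O | intermediate
16 | (1R)-1-[(2R,3R)-3-(3-methylbutanoyloxy)-2-(prop-1-en-2-yl)-2,3-dihydro-1-benzofuran-5-yl]ethyl 3-methylbutanoate | C=C(C)[C@H]1Oc2ccc([C@@H](C)OC(=O)CC(C)C)cc2[C@H]1OC(=O)CC(C)C | intermediate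
17 | (1R)-1-[(2R,3R)-2-(3-hydroxyprop-1-en-2-yl)-3-(3-methylbutanoyloxy)-2,3-dihydro-1-benzofuran-5-yl]ethyl 3-methylbutanoate | C=C(CO)[C@H]1Oc2ccc([C@@H](C)OC(=O)CC(C)C)cc2[C@H]1OC(=O)CC(C)C | intermediate
18 | (1R)-1-[(2R,3R)-3-(3-methylbutanoyloxy)-2-(3-oxoprop-1-en-2-yl)-2,3-dihydro-1-benzofuran-5-yl]ethyl 3-methylbutanoate | C=C(C=O)[C@H]1Oc2ccc([C@@H](C)OC(=O)CC(C)C)cc2[C@H]1OC(=O)CC(C)C | target

Total step count: 12. Longest linear sequence: 12 steps (1 to 18).

## Steps most likely to fail

**Step 6 (key aldol).** The aldol may lose water through its own enamine or enol to the aromatic 2-acetylbenzofuran. Retro-aldol equilibration at long reaction times may also erode the cis and facial selectivity. If the ring forms with the opposite absolute sense, D-proline would give the needed antipode.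

The fallback replaces enamine catalysis by a metal-templated aldol and sets out from 10. MgBr2·OEt2 and iPr2NEt in CH2Cl2 at −20 °C should enolise the aryloxy-activated methylene by soft enolisation. The magnesium enolate should close ring B through a chelated closed transition state to a cis aldolate, which is held as a chelate and is quenched cold with pH 7 buffer. Catalyst control of the absolute configuration is given up in this variant. The ring would form in both cis senses, giving 12 together with (1R)-1-[(2R,3S)-2-acetyl-3-hydroxy-2,3-dihydro-1-benzofuran-5-yl]ethyl 3-methylbutanoate F1. Because the (R)-ester centre is already fixed, these two are diastereomers and would be separated by preparative chromatography. The fallback comes back to the route at 12.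

**Step 8 (methylenation).** The Lewis-acidic titanium reagent may ionise the para-alkoxybenzylic ester or the C3 silyl ether, with elimination towards the benzofuran. The hindered ketone may also react incompletely.

The fallback is a Peterson olefination and sets out from 13. Me3SiCH2Li with CeCl3 in THF at −78 °C should add to the ketone faster than to the ester and without enolisation. This would give (1R)-1-[(2S,3R)-2-[2-hydroxy-1-(trimethylsilyl)propan-2-yl]-3-(triethylsilyloxy)-2,3-dihydro-1-benzofuran-5-yl]ethyl 3-methylbutanoate F2 as a mixture at the new carbinol carbon. HF·pyridine in THF should then bring about the acid-type anti elimination to the isopropenyl group and remove the triethylsilyl group in the same operation. The fallback comes back to the route at 15, bypassing 14.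

**Step 11 (allylic oxidation).** The 1,1-disubstituted alkene may be oxidised sluggishly. Hydrogen abstraction at C2–H may compete and would open ring B. Over-oxidation is a further risk.

The fallback is a Schenck ene reaction with singlet oxygen and sets out from 16. O2, tetraphenylporphyrin and visible light in CH2Cl2 at 0 °C should give the allylic hydroperoxide on the former methyl carbon. This is (1R)-1-[(2R,3R)-2-(3-hydroperoxyprop-1-en-2-yl)-3-(3-methylbutanoyloxy)-2,3-dihydro-1-benzofuran-5-yl]ethyl 3-methylbutanoate F3. Reduction with PPh3 would give the allylic alcohol. The fallback comes back to the route at 17.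

## Further compounds

F1 | step 6 | (1R)-1-[(2R,3S)-2-acetyl-3-hydroxy-2,3-dihydro-1-benzofuran-5-yl]ethyl 3-methylbutanoate | CC(=O)[C@@H]1Oc2ccc([C@@H](C)OC(=O)CC(C)C)cc2[C@@H]1O
F2 | step 8 | (1R)-1-[(2S,3R)-2-[2-hydroxy-1-(trimethylsilyl)propan-2-yl]-3-(triethylsilyloxy)-2,3-dihydro-1-benzofuran-5-yl]ethyl 3-methylbutanoate | CC(O)(C[Si](C)(C)C)[C@H]1Oc2ccc([C@@H](C)OC(=O)CC(C)C)cc2[C@H]1O[Si](CC)(CC)CC
F3 | step 11 | (1R)-1-[(2R,3R)-2-(3-hydroperoxyprop-1-en-2-yl)-3-(3-methylbutanoyloxy)-2,3-dihydro-1-benzofuran-5-yl]ethyl 3-methylbutanoate | C=C(COO)[C@H]1Oc2ccc([C@@H](C)OC(=O)CC(C)C)cc2[C@H]1OC(=O)CC(C)C
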